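**Retrosynthetic overview**
1. The ester C–O bond is cut last: Steglich esterification of linoleic acid with the monocyclic diterpene alcohol.
2. Side chain: the sp3–sp2 bond next to the 6E alkene is made by B-alkyl Suzuki coupling. The 6E geometry comes from Negishi carboalumination of a terminal alkyne, the 2E geometry from commercial (E)-3-methylpent-2-en-4-yn-1-ol.
3. Ring (the only ring, formed once): a formal [3+3] annulation of acrolein onto the C6–C1–C2 unit. C5–C6 forms by radical conjugate addition and C2=C3 by intramolecular Wittig olefination, in one flask (ring locants: C1 carries the chain, C2 the methyl, C6 the gem-dimethyl group).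
4. Enabling feature: the cyclobutane of a cis-pinonic acid derivative. Its gem-dimethyl carbon (future C6) sits between the phosphonium-bearing arm (future C1/C2) and the ring carbon that holds the CH2CO2N(phthaloyl) arm. Decarboxylation puts a radical next to the four-membered ring, and strain-releasing β-scission gives the tertiary C6 radical and leaves an allyl handle on C1.
5. Stereocentre: C1 of the target is the bridgehead carbon of (1R,5R)-(+)-α-pinene next to its methyl-bearing alkene carbon, carried through untouched.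

Key step: step 7

Assumption: (1R,5R)-(+)-α-pinene of high enantiomeric purity is used, so that this bridgehead carbon is the only source of the target's stereocentre.

**Route**

Step 1
Reactants: 1 (1R,5R)-(+)-α-pinene
Product: 2 cis-pinonic acid, 2-[(1S,3S)-3-acetyl-2,2-dimethylcyclobutyl]acetic acid
Conditions: RuCl3 hydrate (2 mol %), NaIO4, CCl4/MeCN/H2O, rt
Reagents that add atoms: sodium periodate [Na+].[O-]I(=O)(=O)=O; water O
Why: RuO4 formed in situ cleaves the trisubstituted alkene to ketone and carboxylic acid (Ru-catalysed oxidative cleavage) without touching the two stereocentres, whose cis relation is fixed by the bicycle.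

Step 2
Reactants: 2 cis-pinonic acid
Product: 3 benzyl 2-[(1S,3S)-3-acetyl-2,2-dimethylcyclobutyl]acetate
Conditions: BnBr, KHCO3, DMF, rt
Reagents that add atoms: benzyl bromide BrCc1ccccc1
Why: O-alkylation of the carboxylate by SN2 on benzyl bromide under a base too weak to epimerise the ring carbon next to the ketone.

Step 3
Reactants: 3 benzyl 2-[(1S,3S)-3-acetyl-2,2-dimethylcyclobutyl]acetate
Product: 5 benzyl 2-[(1S,3S)-2,2-dimethyl-3-[1-(trifluoromethanesulfonyloxy)ethenyl]cyclobutyl]acetate, via lithium enolate 4 (not isolated)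
Conditions: LDA, THF, −78 °C; then PhNTf2, −78 to 0 °C
Reagents that add atoms: N-phenylbis(trifluoromethanesulfonimide) O=S(=O)(N(c1ccccc1)S(=O)(=O)C(F)(F)F)C(F)(F)F
Why: kinetic deprotonation of the methyl ketone at the methyl group and O-sulfonylation of the enolate (kinetic enol triflate formation) leave the adjacent ring stereocentre untouched.

Step 4
Reactants: 5 benzyl 2-[(1S,3S)-2,2-dimethyl-3-[1-(trifluoromethanesulfonyloxy)ethenyl]cyclobutyl]acetate
Product: 6 [1-[(1S,3S)-3-(2-benzyloxy-2-oxoethyl)-2,2-dimethylcyclobutyl]ethenyl]triphenylphosphonium trifluoromethanesulfonate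
Conditions: PPh3, Pd(PPh3)4 (3 mol %), THF, 65 °C
Reagents that add atoms: triphenylphosphine c1ccc(cc1)P(c1ccccc1)c1ccccc1
Why: oxidative addition of zerovalent palladium to the vinyl triflate and P–C reductive elimination with PPh3 (Pd-catalysed phosphination of a vinyl triflate) install phosphorus without a substitution at a hindered sp3 carbon.

Step 5
Reactants: 6 [1-[(1S,3S)-3-(2-benzyloxy-2-oxoethyl)-2,2-dimethylcyclobutyl]ethenyl]triphenylphosphonium trifluoromethanesulfonate
Product: 7 [1-[(1S,3S)-3-(carboxymethyl)-2,2-dimethylcyclobutyl]ethyl]triphenylphosphonium trifluoromethanesulfonate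
Conditions: H2 (4 bar), Pd/C (10% Pd), MeOH, rt
Reagents that add atoms: none
Why: heterogeneous catalytic hydrogenation should saturate the 1,1-disubstituted alkene and cleave the benzyl ester by hydrogenolysis in the same operation; the new phosphonium-bearing centre forms without control, which is harmless because it becomes sp2 in step 7.

Step 6
Reactants: 7 [1-[(1S,3S)-3-(carboxymethyl)-2,2-dimethylcyclobutyl]ethyl]triphenylphosphonium trifluoromethanesulfonate
Product: 8 [1-[(1S,3S)-3-[2-(1,3-dioxoisoindolin-2-yl)oxy-2-oxoethyl]-2,2-dimethylcyclobutyl]ethyl]triphenylphosphonium trifluoromethanesulfonate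
Conditions: N-hydroxyphthalimide, DIC, DMAP (cat.), CH2Cl2, rt
Reagents that add atoms: N-hydroxyphthalimide O=C1c2ccccc2C(=O)N1O
Why: carbodiimide-mediated esterification (Steglich type) turns the acid into the redox-active N-acyloxyphthalimide under neutral conditions that the phosphonium salt tolerates.

Step 7
Reactants: 8 [1-[(1S,3S)-3-[2-(1,3-dioxoisoindolin-2-yl)oxy-2-oxoethyl]-2,2-dimethylcyclobutyl]ethyl]triphenylphosphonium trifluoromethanesulfonate; 9 acrolein
Product: 12 (6S)-1,5,5-trimethyl-6-(prop-2-en-1-yl)cyclohex-1-ene, via aldehyde phosphonium triflate 10 (not isolated), via phosphorus ylide 11 (not isolated)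
Conditions: Ru(bpy)3(PF6)2 (1 mol %), Hantzsch ester (excess), 9 added slowly, CH2Cl2 (dilute), blue LEDs, rt; then evaporation, THF, KOtBu, −40 °C to rt, same flask
Reagents that add atoms: none
Why: Proposed new method: single-electron reduction of the N-acyloxyphthalimide by the photoreduced Ru(bpy)3 complex gives, after loss of CO2 and phthalimide anion, a primary cyclobutylcarbinyl radical that opens by β-scission of the ring bond to the gem-dimethyl carbon (strain release, tertiary radical); this radical adds to the β-carbon of acrolein (Giese addition), the α-formyl radical takes a hydrogen atom from the Hantzsch ester to give 10, and KOtBu then forms ylide 11, which closes onto the new aldehyde by intramolecular Wittig olefination. The closest known reaction types are the visible-light decarboxylative Giese addition of N-acyloxyphthalimides, the ring opening of cyclobutylcarbinyl radicals, and the intramolecular Wittig reaction as used in Michael–Wittig [3+3] cyclohexadiene annulations of allylidenephosphoranes; their union in one flask on a phosphonium-bearing redox-active ester is new. The only ring closes in the 6-exo-trig mode of the Wittig step (ylide carbon onto the aldehyde carbon through the oxaphosphetane), so the ring alkene must be cis and can lie only between these two carbons. No stereocentre is created: the ring carbon that carries the allyl group keeps the configuration of the pinene-derived cyclobutane carbon, which is neither deprotonated nor ionised, and the phosphonium-bearing centre (both epimers) becomes sp2. The step needs ring opening to outrun capture of the unopened radical and hydrogen transfer to outrun 6-exo attack of the α-formyl radical on the new allyl group, which the strained gem-dimethyl-substituted ring, a low stationary concentration of acrolein and an excess of the polarity-matched Hantzsch ester should secure; it also needs the ylide to meet only the tethered aldehyde, which removal of acrolein before the base secures.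

Step 8
Reactants: 12 (6S)-1,5,5-trimethyl-6-(prop-2-en-1-yl)cyclohex-1-ene
Product: 14 3-[(1S)-2,6,6-trimethylcyclohex-2-en-1-yl]propan-1-ol, via alkylborane 13 (not isolated)
Conditions: 9-BBN, THF, 0 °C to rt; then NaOH, H2O2
Reagents that add atoms: hydrogen peroxide OO
Why: hydroboration–oxidation, in which the bulky borane adds anti-Markovnikov to the monosubstituted alkene only and the hindered trisubstituted ring alkene should stay intact.

Step 9
Reactants: 14 3-[(1S)-2,6,6-trimethylcyclohex-2-en-1-yl]propan-1-ol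
Product: 15 3-[(1S)-2,6,6-trimethylcyclohex-2-en-1-yl]propanal
Conditions: Dess–Martin periodinane, CH2Cl2, rt
Reagents that add atoms: none
Why: Dess–Martin oxidation of the primary alcohol stops at the aldehyde under non-basic conditions.

Step 10
Reactants: 15 3-[(1S)-2,6,6-trimethylcyclohex-2-en-1-yl]propanal
Product: 16 (6S)-6-(but-3-yn-1-yl)-1,5,5-trimethylcyclohex-1-ene
Conditions: dimethyl (1-diazo-2-oxopropyl)phosphonate, K2CO3, MeOH, rt
Reagents that add atoms: dimethyl (1-diazo-2-oxopropyl)phosphonate COP(=O)(OC)C(=[N+]=[N-])C(C)=O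
Why: Seyferth–Gilbert homologation with the Ohira–Bestmann reagent converts the aldehyde into the terminal alkyne with one added carbon under mild base.

Step 11
Reactants: 16 (6S)-6-(but-3-yn-1-yl)-1,5,5-trimethylcyclohex-1-ene
Product: 18 (6S)-6-[(3E)-4-iodo-3-methylbut-3-en-1-yl]-1,5,5-trimethylcyclohex-1-ene, via alkenylalane 17 (not isolated)
Conditions: Me3Al, Cp2ZrCl2, CH2Cl2, 0 °C to rt; then I2, THF, −30 °C
Reagents that add atoms: trimethylaluminium C[Al](C)C; iodine II
Why: Negishi Zr-catalysed carboalumination adds methyl and aluminium syn across the terminal alkyne with methyl on the internal carbon, and iodinolysis with retention gives the (E)-iodide that fixes the 6E geometry.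

Step 12
Reactants: 19 (2E)-3-methylpent-2-en-4-yn-1-ol
Product: 20 tert-butyldimethyl{[(2E)-3-methylpent-2-en-4-yn-1-yl]oxy}silane
Conditions: TBSCl, imidazole, DMF, rt
Reagents that add atoms: tert-butyldimethylsilyl chloride CC(C)(C)[Si](C)(C)Cl
Why: silyl ether protection of the primary allylic alcohol keeps the hydroxyl from consuming borane in step 14.

Step 13
Reactants: 20 tert-butyldimethyl{[(2E)-3-methylpent-2-en-4-yn-1-yl]oxy}silane
Product: 21 tert-butyldimethyl{[(2E)-3-methylpenta-2,4-dien-1-yl]oxy}silane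
Conditions: H2 (1 atm), Pd/CaCO3 poisoned with Pb(OAc)2, quinoline, hexane, rt
Reagents that add atoms: none
Why: partial hydrogenation on poisoned palladium reduces the terminal alkyne to the vinyl group and leaves the trisubstituted (E)-alkene.

Step 14
Reactants: 21 tert-butyldimethyl{[(2E)-3-methylpenta-2,4-dien-1-yl]oxy}silane; 18 (6S)-6-[(3E)-4-iodo-3-methylbut-3-en-1-yl]-1,5,5-trimethylcyclohex-1-ene
Product: 23 tert-butyl{[(2E,6E)-3,7-dimethyl-9-[(1S)-2,6,6-trimethylcyclohex-2-en-1-yl]nona-2,6-dien-1-yl]oxy}dimethylsilane, via alkylborane 22 (not isolated)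
Conditions: 21, 9-BBN, THF, rt; then 18, Pd(dppf)Cl2 (5 mol %), AsPh3, Cs2CO3, DMF/H2O, rt
Reagents that add atoms: none
Why: 9-BBN hydroborates the terminal vinyl group of the diene, and B-alkyl Suzuki–Miyaura coupling with the vinyl iodide forms the sp3–sp2 bond with retention of both alkene geometries.

Step 15
Reactants: 23 tert-butyl{[(2E,6E)-3,7-dimethyl-9-[(1S)-2,6,6-trimethylcyclohex-2-en-1-yl]nona-2,6-dien-1-yl]oxy}dimethylsilane
Product: 24 (2E,6E)-3,7-dimethyl-9-[(1S)-2,6,6-trimethylcyclohex-2-en-1-yl]nona-2,6-dien-1-ol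
Conditions: TBAF, THF, 0 °C to rt
Reagents that add atoms: none
Why: fluoride-mediated desilylation frees the allylic alcohol.

Step 16
Reactants: 24 (2E,6E)-3,7-dimethyl-9-[(1S)-2,6,6-trimethylcyclohex-2-en-1-yl]nona-2,6-dien-1-ol; 25 linoleic acid
Product: 26 (2E,6E)-3,7-dimethyl-9-[(1S)-2,6,6-trimethylcyclohex-2-en-1-yl]nona-2,6-dien-1-yl (9Z,12Z)-octadeca-9,12-dienoate
Conditions: DCC, DMAP (cat.), CH2Cl2, 0 °C to rt, argon
Reagents that add atoms: none
Why: Steglich esterification under neutral conditions should join acid and allylic alcohol without isomerising the skipped (Z,Z)-diene or the allylic system.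

**Compound list**
1 | (1R,5R)-(+)-α-pinene | CC1=CC[C@@H]2C[C@H]1C2(C)C | starting material
2 | cis-pinonic acid, 2-[(1S,3S)-3-acetyl-2,2-dimethylcyclobutyl]acetic acid | CC(=O)[C@H]1C[C@@H](CC(=O)O)C1(C)C | intermediate
3 | benzyl 2-[(1S,3S)-3-acetyl-2,2-dimethylcyclobutyl]acetate | CC(=O)[C@H]1C[C@@H](CC(=O)OCc2ccccc2)C1(C)C | intermediate
4 | lithium enolate of 3 (not isolated) | [Li+].C=C([O-])[C@H]1C[C@@H](CC(=O)OCc2ccccc2)C1(C)C | intermediate
5 | benzyl 2-[(1S,3S)-2,2-dimethyl-3-[1-(trifluoromethanesulfonyloxy)ethenyl]cyclobutyl]acetate | C=C(OS(=O)(=O)C(F)(F)F)[C@H]1C[C@@H](CC(=O)OCc2ccccc2)C1(C)C | intermediate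
6 | [1-[(1S,3S)-3-(2-benzyloxy-2-oxoethyl)-2,2-dimethylcyclobutyl]ethenyl]triphenylphosphonium trifluoromethanesulfonate | C=C([C@H]1C[C@@H](CC(=O)OCc2ccccc2)C1(C)C)[P+](c1ccccc1)(c1ccccc1)c1ccccc1.[O-]S(=O)(=O)C(F)(F)F | intermediate
7 | [1-[(1S,3S)-3-(carboxymethyl)-2,2-dimethylcyclobutyl]ethyl]triphenylphosphonium trifluoromethanesulfonate (both epimers at the phosphonium-bearing carbon) | CC([C@H]1C[C@@H](CC(=O)O)C1(C)C)[P+](c1ccccc1)(c1ccccc1)c1ccccc1.[O-]S(=O)(=O)C(F)(F)F | intermediate
8 | [1-[(1S,3S)-3-[2-(1,3-dioxoisoindolin-2-yl)oxy-2-oxoethyl]-2,2-dimethylcyclobutyl]ethyl]triphenylphosphonium trifluoromethanesulfonate (both epimers at the phosphonium-bearing carbon) | CC([C@H]1C[C@@H](CC(=O)ON2C(=O)c3ccccc3C2=O)C1(C)C)[P+](c1ccccc1)(c1ccccc1)c1ccccc1.[O-]S(=O)(=O)C(F)(F)F | intermediate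
9 | acrolein, prop-2-enal | C=CC=O | starting material
10 | [(3S)-4,4-dimethyl-7-oxo-3-(prop-2-en-1-yl)heptan-2-yl]triphenylphosphonium trifluoromethanesulfonate (not isolated) | C=CC[C@H](C(C)[P+](c1ccccc1)(c1ccccc1)c1ccccc1)C(C)(C)CCC=O.[O-]S(=O)(=O)C(F)(F)F | intermediate
11 | (5S)-4,4-dimethyl-5-(prop-2-en-1-yl)-6-(triphenyl-λ5-phosphanylidene)heptanal (not isolated) | C=CC[C@H](C(C)=P(c1ccccc1)(c1ccccc1)c1ccccc1)C(C)(C)CCC=O | intermediate
12 | (6S)-1,5,5-trimethyl-6-(prop-2-en-1-yl)cyclohex-1-ene | C=CC[C@@H]1C(C)=CCCC1(C)C | intermediate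
13 | 9-[3-[(1S)-2,6,6-trimethylcyclohex-2-en-1-yl]propyl]-9-borabicyclo[3.3.1]nonane (not isolated) | B1(CCC[C@@H]3C(C)=CCCC3(C)C)C2CCCC1CCC2 | intermediate
14 | 3-[(1S)-2,6,6-trimethylcyclohex-2-en-1-yl]propan-1-ol | OCCC[C@@H]1C(C)=CCCC1(C)C | intermediate
15 | 3-[(1S)-2,6,6-trimethylcyclohex-2-en-1-yl]propanal | O=CCC[C@@H]1C(C)=CCCC1(C)C | intermediate
16 | (6S)-6-(but-3-yn-1-yl)-1,5,5-trimethylcyclohex-1-ene | C#CCC[C@@H]1C(C)=CCCC1(C)C | intermediate
17 | dimethyl[(1E)-2-methyl-4-[(1S)-2,6,6-trimethylcyclohex-2-en-1-yl]but-1-en-1-yl]alumane (not isolated) | C[Al](C)/C=C(\C)CC[C@@H]1C(C)=CCCC1(C)C | intermediate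
18 | (6S)-6-[(3E)-4-iodo-3-methylbut-3-en-1-yl]-1,5,5-trimethylcyclohex-1-ene | I/C=C(\C)CC[C@@H]1C(C)=CCCC1(C)C | intermediate
19 | (2E)-3-methylpent-2-en-4-yn-1-ol | C#C/C(C)=C/CO | starting material
20 | tert-butyldimethyl{[(2E)-3-methylpent-2-en-4-yn-1-yl]oxy}silane | C#C/C(C)=C/CO[Si](C)(C)C(C)(C)C | intermediate
21 | tert-butyldimethyl{[(2E)-3-methylpenta-2,4-dien-1-yl]oxy}silane | C=C/C(C)=C/CO[Si](C)(C)C(C)(C)C | intermediate
22 | 9-[(3E)-5-(tert-butyldimethylsilyloxy)-3-methylpent-3-en-1-yl]-9-borabicyclo[3.3.1]nonane (not isolated) | CC(C)(C)[Si](C)(C)OC/C=C(\C)CCB1C2CCCC1CCC2 | intermediate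
23 | tert-butyl{[(2E,6E)-3,7-dimethyl-9-[(1S)-2,6,6-trimethylcyclohex-2-en-1-yl]nona-2,6-dien-1-yl]oxy}dimethylsilane | CC(C)(C)[Si](C)(C)OC/C=C(\C)CC/C=C(\C)CC[C@@H]1C(C)=CCCC1(C)C | intermediate
24 | (2E,6E)-3,7-dimethyl-9-[(1S)-2,6,6-trimethylcyclohex-2-en-1-yl]nona-2,6-dien-1-ol | OC/C=C(\C)CC/C=C(\C)CC[C@@H]1C(C)=CCCC1(C)C | intermediate
25 | linoleic acid, (9Z,12Z)-octadeca-9,12-dienoic acid | CCCCC/C=C\C/C=C\CCCCCCCC(=O)O | starting material
26 | (2E,6E)-3,7-dimethyl-9-[(1S)-2,6,6-trimethylcyclohex-2-en-1-yl]nona-2,6-dien-1-yl (9Z,12Z)-octadeca-9,12-dienoate | CCCCC/C=C\C/C=C\CCCCCCCC(=O)OC/C=C(\C)CC/C=C(\C)CC[C@@H]1C(C)=CCCC1(C)C | target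

**Step count**
Total: 16 steps. Longest linear sequence: 14 steps (steps 1 to 11, then 14 to 16).

**Steps most likely to fail**

Step 7 (proposed new method). Acrolein may capture the primary radical before the cyclobutane has opened. The α-formyl radical may attack the new allyl group before it takes up hydrogen. The ylide may be lost to enolisation of the aldehyde or to left-over acrolein. The fallback uses known chemistry in two separate operations, sets out from cis-pinonic acid 2 and keeps its ketone. The acid would be converted (N-hydroxyphthalimide, DIC, DMAP, CH2Cl2) into 1,3-dioxoisoindolin-2-yl 2-[(1S,3S)-3-acetyl-2,2-dimethylcyclobutyl]acetate F1. Visible-light reduction (Ru(bpy)3(PF6)2, Hantzsch ester, CH2Cl2, slow addition of acrolein 9) should give, by decarboxylation, ring opening and Giese addition, (5S)-5-acetyl-4,4-dimethyloct-7-enal F2. Intramolecular McMurry coupling (TiCl3(DME)1.5, Zn–Cu couple, DME, reflux, slow addition) would then join the ketone and aldehyde carbons, and the route is rejoined at 12.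

Step 5. The cationic, hindered 1,1-disubstituted alkene may resist hydrogenation, so that reduction stops after debenzylation. The fallback sets out from 6 and reduces the alkene by a polar path instead. Conjugate addition of hydride (NaBH4, MeOH, −20 °C) to the vinylphosphonium salt gives the ylide, which methanol protonates to [1-[(1S,3S)-3-(2-benzyloxy-2-oxoethyl)-2,2-dimethylcyclobutyl]ethyl]triphenylphosphonium trifluoromethanesulfonate F3. Hydrogenolysis of the benzyl ester alone (H2, Pd/C, MeOH) then returns to the route at 7.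

Step 14. Hydroboration may go to the internal double bond of the conjugated diene or take place twice, and slow transmetallation may lead to reduction of the iodide. The fallback sets out from 18 and builds the last isoprene unit by iteration of the alkyne chemistry. Negishi coupling (Pd(PPh3)4, THF) of 18 with [4-(trimethylsilyl)but-3-yn-1-yl]zinc bromide F4, made from commercial (4-bromobut-1-yn-1-yl)trimethylsilane and activated zinc, should give trimethyl[(5E)-6-methyl-8-[(1S)-2,6,6-trimethylcyclohex-2-en-1-yl]oct-5-en-1-yn-1-yl]silane F5. Desilylation (K2CO3, MeOH) gives (6S)-1,5,5-trimethyl-6-[(3E)-3-methyloct-3-en-7-yn-1-yl]cyclohex-1-ene F6. A second Zr-catalysed carboalumination (Me3Al, Cp2ZrCl2) followed by paraformaldehyde returns to the route at alcohol 24.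

**Further compounds**
F1 | step 7 | 1,3-dioxoisoindolin-2-yl 2-[(1S,3S)-3-acetyl-2,2-dimethylcyclobutyl]acetate | CC(=O)[C@H]1C[C@@H](CC(=O)ON2C(=O)c3ccccc3C2=O)C1(C)C
F2 | step 7 | (5S)-5-acetyl-4,4-dimethyloct-7-enal | C=CC[C@H](C(C)=O)C(C)(C)CCC=O
F3 | step 5 | [1-[(1S,3S)-3-(2-benzyloxy-2-oxoethyl)-2,2-dimethylcyclobutyl]ethyl]triphenylphosphonium trifluoromethanesulfonate | CC([C@H]1C[C@@H](CC(=O)OCc2ccccc2)C1(C)C)[P+](c1ccccc1)(c1ccccc1)c1ccccc1.[O-]S(=O)(=O)C(F)(F)F
F4 | step 14 | [4-(trimethylsilyl)but-3-yn-1-yl]zinc bromide | C[Si](C)(C)C#CCC[Zn]Br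
F5 | step 14 | trimethyl[(5E)-6-methyl-8-[(1S)-2,6,6-trimethylcyclohex-2-en-1-yl]oct-5-en-1-yn-1-yl]silane | C[Si](C)(C)C#CCC/C=C(\C)CC[C@@H]1C(C)=CCCC1(C)C
F6 | step 14 | (6S)-1,5,5-trimethyl-6-[(3E)-3-methyloct-3-en-7-yn-1-yl]cyclohex-1-ene | C#CCC/C=C(\C)CC[C@@H]1C(C)=CCCC1(C)C
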